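Cuts (isoflavan numbering: ring C = O1-C2-C3-C4, ring B = C1'-C6', pyran ring D fused at C3'/C4' with C2''-C4''): first the four silicon-based O-protecting groups, then the C3-C1' bond. This gives a 3-bromo-4-silyloxychroman (rings A/C) and a C1'-metalated chroman-3-ol ether (rings B/D).
Enabling feature: C3 is a secondary ring-C carbon next to the C4 carbinol, so a planar C3 radical can be arylated anti to a bulky C4-OSi group (3,4-trans, both C-Br epimers converge). C1' is the only free position ortho to O-2', because C3' carries the ring-D CH2, so directed metalation can give only the C1' nucleophile.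
Rings A/C forward: 7-hydroxychroman-4-one, TIPS ether, 3-bromo ketone, asymmetric transfer hydrogenation (sets C4), TBS ether.
Rings B/D forward: cyclohexane-1,3-dione and prenal build ring D on the carbon between the two oxygens, ring B is then aromatised. SEM ether, asymmetric epoxidation (sets C3''), hydride opening at C4'' and a TBS ether follow.
Union and end: ortho-lithiation, Mg transmetalation and cobalt-catalysed radical cross-coupling form C3-C1' at the final oxidation level. One fluoride step then frees the acid-sensitive tetraol without any acid.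
Stereochemistry: C4 from the (S,S)-Ru catalyst, C3 relayed from C4 in the coupling, C3'' from the (R,R)-Mn(salen) catalyst.

Key step: step 11

Remark: the SMILES is read as (3R,4S), that is 3,4-trans (aryl and 4-OH on opposite faces of ring C), and (3''R). The 4-OH is a 2,4-dioxygenated benzylic alcohol next to a free 2'-OH and is assumed to close to the pterocarpan under acid, so no acidic operation follows its release.

Step 1
Reactants: 1 7-hydroxychroman-4-one
Product: 2 7-(triisopropylsilyloxy)chroman-4-one
Conditions: TIPSCl, imidazole, DMF, rt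
Reagents that add atoms: triisopropylsilyl chloride, CC(C)[Si](Cl)(C(C)C)C(C)C
Why: Imidazole-promoted silylation of the only OH gives an aryl TIPS ether that should tolerate HBr, HCO2H/Et3N and ArMgBr and leaves with fluoride at the end.

Step 2
Reactants: 2 7-(triisopropylsilyloxy)chroman-4-one
Product: 3 rac-3-bromo-7-(triisopropylsilyloxy)chroman-4-one
Conditions: CuBr2 (2 equiv), EtOAc/CHCl3 1:1, reflux
Reagents that add atoms: copper(II) bromide, Br[Cu]Br
Why: Heterogeneous CuBr2 α-bromination of an aryl ketone proceeds through the enol at C3, the only enolisable position, and should spare the carbonyl-deactivated ring A; the new C3 centre is racemic, which is acceptable because it is erased in step 11.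

Step 3
Reactants: 3 rac-3-bromo-7-(triisopropylsilyloxy)chroman-4-one
Product: 4 (3S,4R)-3-bromo-7-(triisopropylsilyloxy)chroman-4-ol (cis)
Conditions: RuCl(p-cymene)[(S,S)-TsDPEN] (1 mol %), HCO2H/Et3N 5:2, EtOAc, rt
Reagents that add atoms: none
Why: In this Noyori-Ikariya asymmetric transfer hydrogenation with dynamic kinetic resolution, a reaction type known for cyclic α-halo aryl ketones, C3 epimerises through the enol while the (S,S) catalyst delivers hydride to the face that gives the spatial arrangement of (S)-chroman-4-ol (formally 4R here because Br raises C3 in the CIP order) and prefers the enantiomer with Br anti to the incoming hydride, so the cis bromohydrin should result.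

Step 4
Reactants: 4 (3S,4R)-3-bromo-7-(triisopropylsilyloxy)chroman-4-ol
Product: 5 (3S,4R)-3-bromo-4-(tert-butyldimethylsilyloxy)-7-(triisopropylsilyloxy)chroman
Conditions: TBSOTf, 2,6-lutidine, CH2Cl2, -78 to 0 °C
Reagents that add atoms: tert-butyldimethylsilyl triflate, CC(C)(C)[Si](C)(C)OS(=O)(=O)C(F)(F)F
Why: Buffered silylation at oxygen leaves C4 untouched, installs the bulky group that will steer step 11 and masks the ionisable benzylic alcohol, and the cis Br/O arrangement excludes epoxide closure.

Step 5
Reactants: 6 cyclohexane-1,3-dione; 7 3-methylbut-2-enal (prenal)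
Product: 8 2,2-dimethyl-7,8-dihydro-2H-chromen-5(6H)-one
Conditions: ethylenediammonium diacetate (10 mol %), MeOH, rt to 50 °C
Reagents that add atoms: none
Why: Knoevenagel condensation at the carbon between the two carbonyls followed by oxa-6π electrocyclisation (formal [3+3]) places ring D exactly where the target has it, between the two ring-B oxygens, with no regioisomer possible.

Step 6
Reactants: 8 2,2-dimethyl-7,8-dihydro-2H-chromen-5(6H)-one
Product: 11 2,2-dimethyl-2H-chromen-5-ol, via selenide 9 (not isolated), via selenoxide 10 (not isolated)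
Conditions: LDA (commercial solution), THF, -78 °C, then PhSeCl; crude selenide: 30 % H2O2, pyridine, CH2Cl2, 0 °C to rt
Reagents that add atoms: none
Why: Kinetic α'-deprotonation of the vinylogous ester (Stork-Danheiser regiochemistry), selenenylation and selenoxide syn-elimination give a cross-conjugated dienone that tautomerises to the phenol, so ring B is aromatised without touching the chromene double bond.

Step 7
Reactants: 11 2,2-dimethyl-2H-chromen-5-ol
Product: 12 2,2-dimethyl-5-{[2-(trimethylsilyl)ethoxy]methoxy}-2H-chromene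
Conditions: SEMCl, iPr2NEt, CH2Cl2, 0 °C to rt
Reagents that add atoms: 2-(trimethylsilyl)ethoxymethyl chloride, C[Si](C)(C)CCOCCl
Why: O-alkylation of the phenol gives an acetal-type ether that protects it from the oxidant, later acts as the ortho-metalation director and is removable with fluoride instead of acid.

Step 8
Reactants: 12 2,2-dimethyl-5-{[2-(trimethylsilyl)ethoxy]methoxy}-2H-chromene
Product: 13 (3R,4R)-3,4-epoxy-2,2-dimethyl-5-{[2-(trimethylsilyl)ethoxy]methoxy}chroman
Conditions: (R,R)-Mn(salen)Cl (Jacobsen catalyst, 3 mol %), 4-phenylpyridine N-oxide (cat.), aq NaOCl (pH 11.3), CH2Cl2, 0 °C; filtration through basic alumina, used at once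
Reagents that add atoms: sodium hypochlorite, [Na+].[O-]Cl
Why: In the Jacobsen-Katsuki epoxidation 2,2-dimethylchromenes are the privileged substrate class, and the (R,R) catalyst should deliver oxygen to the face that gives the (3R,4R) epoxide, which fixes C3''.

Step 9
Reactants: 13 (3R,4R)-3,4-epoxy-2,2-dimethyl-5-{[2-(trimethylsilyl)ethoxy]methoxy}chroman
Product: 14 (3R)-2,2-dimethyl-5-{[2-(trimethylsilyl)ethoxy]methoxy}chroman-3-ol
Conditions: LiAlH4, THF, 0 °C; aqueous NaOH work-up
Reagents that add atoms: none
Why: Regioselective reductive epoxide opening occurs by hydride attack at benzylic C4, the less hindered carbon since C3 is neopentyl-like next to CMe2, so the C3-O bond and its (R) configuration are not touched.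

Step 10
Reactants: 14 (3R)-2,2-dimethyl-5-{[2-(trimethylsilyl)ethoxy]methoxy}chroman-3-ol
Product: 15 (3R)-3-(tert-butyldimethylsilyloxy)-2,2-dimethyl-5-{[2-(trimethylsilyl)ethoxy]methoxy}chroman
Conditions: TBSCl, imidazole, DMAP (cat.), DMF, 45 °C
Reagents that add atoms: tert-butyldimethylsilyl chloride, CC(C)(C)[Si](C)(C)Cl
Why: Silylation under non-Lewis-acidic conditions, chosen so that the SEM acetal survives, removes the only acidic proton before the organometallic step.

Step 11
Reactants: 15 (3R)-3-(tert-butyldimethylsilyloxy)-2,2-dimethyl-5-{[2-(trimethylsilyl)ethoxy]methoxy}chroman; 5 (3S,4R)-3-bromo-4-(tert-butyldimethylsilyloxy)-7-(triisopropylsilyloxy)chroman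
Product: 18 (3R,4S)-4-(tert-butyldimethylsilyloxy)-3-[(3R)-3-(tert-butyldimethylsilyloxy)-2,2-dimethyl-5-{[2-(trimethylsilyl)ethoxy]methoxy}chroman-6-yl]-7-(triisopropylsilyloxy)chroman, via aryllithium 16 (not isolated), via arylmagnesium bromide 17 (not isolated)
Conditions: 15, n-BuLi, TMEDA, THF, -78 to 0 °C; MgBr2·OEt2, -20 °C to rt; then added to 5, CoCl2·2LiCl (30 mol %), TMEDA, THF, -20 to 0 °C
Reagents that add atoms: none
Why: n-BuLi/TMEDA is steered by the SEM acetal oxygens to C6 of 15 (the future C1'), the only free position ortho to that oxygen because the other one carries the ring-D methylene, and MgBr2 turns 16 into the milder Grignard reagent 17. Low-valent aryl-cobalt species formed from CoCl2 and 17 abstract bromine from C3 of 5 by single-electron transfer, the planar chroman-3-yl radical recombines with aryl-cobalt, and reductive elimination forms the C3-C1' bond. The closest known reaction type is the cobalt- or iron-mediated Kumada-type coupling of TBS-protected cyclic halohydrins with aryl Grignard reagents, which gives trans-2-arylcycloalkanol ethers. No ring is closed. The one new stereocentre, C3, is controlled by the C4-OTBS group, which sits pseudoaxial on the half-chair of ring C and shields its face, so the aryl group should arrive anti to it and give the 3,4-trans (3R,4S) product whatever the C-Br configuration was, while C4 itself is never touched. The step needs radical capture to outrun β-elimination of silanolate or of the ring aryloxide, which the low temperature, the fast capture and reductive elimination at cobalt and the poor leaving-group quality of OTBS should secure.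

Step 12
Reactants: 18 fully protected trans-isoflavan-4-ol
Product: 19 (3R,4S)-3-[(3R)-3,5-dihydroxy-2,2-dimethylchroman-6-yl]chroman-4,7-diol (target)
Conditions: TBAF (excess), ethylenediamine, THF, 0 °C to rt, then DMPU, 45 °C; pH 7 buffer work-up, Et3N-deactivated silica
Reagents that add atoms: none
Why: Fluoride attacks silicon in all four groups (Si-O cleavage of TIPS and TBS first, then fragmentation of SEM to ethene and formaldehyde, the latter trapped by ethylenediamine), and because the medium stays basic and the SEM group on O-2' falls last, the C4-O bond should not ionise and none of the three stereocentres is touched.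

Compound list
1 | 7-hydroxychroman-4-one | O=C1CCOc2cc(O)ccc12 | starting material
2 | 7-(triisopropylsilyloxy)chroman-4-one | O=C1CCOc2cc(O[Si](C(C)C)(C(C)C)C(C)C)ccc12 | intermediate
3 | rac-3-bromo-7-(triisopropylsilyloxy)chroman-4-one | O=C1C(Br)COc2cc(O[Si](C(C)C)(C(C)C)C(C)C)ccc12 | intermediate
4 | (3S,4R)-3-bromo-7-(triisopropylsilyloxy)chroman-4-ol (cis) | Br[C@H]1COc2cc(O[Si](C(C)C)(C(C)C)C(C)C)ccc2[C@H]1O | intermediate
5 | (3S,4R)-3-bromo-4-(tert-butyldimethylsilyloxy)-7-(triisopropylsilyloxy)chroman | Br[C@H]1COc2cc(O[Si](C(C)C)(C(C)C)C(C)C)ccc2[C@H]1O[Si](C)(C)C(C)(C)C | intermediate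
6 | cyclohexane-1,3-dione | O=C1CCCC(=O)C1 | starting material
7 | 3-methylbut-2-enal | CC(C)=CC=O | starting material
8 | 2,2-dimethyl-7,8-dihydro-2H-chromen-5(6H)-one | CC1(C)C=CC2=C(O1)CCCC2=O | intermediate
9 | 2,2-dimethyl-6-(phenylselanyl)-7,8-dihydro-2H-chromen-5(6H)-one (racemic) | CC1(C)C=CC2=C(O1)CCC([Se]c3ccccc3)C2=O | intermediate
10 | 2,2-dimethyl-6-(phenylseleninyl)-7,8-dihydro-2H-chromen-5(6H)-one | CC1(C)C=CC2=C(O1)CCC([Se](=O)c3ccccc3)C2=O | intermediate
11 | 2,2-dimethyl-2H-chromen-5-ol | CC1(C)C=Cc2c(O)cccc2O1 | intermediate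
12 | 2,2-dimethyl-5-{[2-(trimethylsilyl)ethoxy]methoxy}-2H-chromene | CC1(C)C=Cc2c(OCOCC[Si](C)(C)C)cccc2O1 | intermediate
13 | (3R,4R)-3,4-epoxy-2,2-dimethyl-5-{[2-(trimethylsilyl)ethoxy]methoxy}chroman | CC1(C)Oc2cccc(OCOCC[Si](C)(C)C)c2[C@H]3O[C@H]31 | intermediate
14 | (3R)-2,2-dimethyl-5-{[2-(trimethylsilyl)ethoxy]methoxy}chroman-3-ol | CC1(C)Oc2cccc(OCOCC[Si](C)(C)C)c2C[C@H]1O | intermediate
15 | (3R)-3-(tert-butyldimethylsilyloxy)-2,2-dimethyl-5-{[2-(trimethylsilyl)ethoxy]methoxy}chroman | CC1(C)Oc2cccc(OCOCC[Si](C)(C)C)c2C[C@H]1O[Si](C)(C)C(C)(C)C | intermediate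
16 | 6-lithio derivative of 15 | CC1(C)Oc2ccc([Li])c(OCOCC[Si](C)(C)C)c2C[C@H]1O[Si](C)(C)C(C)(C)C | intermediate
17 | 6-(bromomagnesio) derivative of 15 | CC1(C)Oc2ccc([Mg]Br)c(OCOCC[Si](C)(C)C)c2C[C@H]1O[Si](C)(C)C(C)(C)C | intermediate
18 | (3R,4S,3''R) fully protected trans-isoflavan-4-ol (7-OTIPS, 4-OTBS, 2'-OSEM, 3''-OTBS) | CC1(C)Oc2ccc([C@@H]3COc4cc(O[Si](C(C)C)(C(C)C)C(C)C)ccc4[C@H]3O[Si](C)(C)C(C)(C)C)c(OCOCC[Si](C)(C)C)c2C[C@H]1O[Si](C)(C)C(C)(C)C | intermediate
19 | (3R,4S)-3-[(3R)-3,5-dihydroxy-2,2-dimethylchroman-6-yl]chroman-4,7-diol | CC1(C)Oc2ccc([C@@H]3COc4cc(O)ccc4[C@H]3O)c(O)c2C[C@H]1O | target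

Total steps: 12. Longest linear sequence: 8 (steps 5 to 12).

Steps most likely to fail

**1. Step 11.**
- What may go wrong: β-elimination at the C3 radical or organocobalt stage, slow transfer of the ortho-substituted aryl group to cobalt, or too weak a facial bias at C3.
- The fallback uses an sp2-sp2 coupling and sets both ring-C stereocentres afterwards by reagent control. It sets out from 4 and 15 and comes back at 19.
- Acid-catalysed dehydration of 4 (cat. TsOH, toluene, 80 °C) should give 3-bromo-7-(triisopropylsilyloxy)-2H-chromene F1.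
- Aryllithium 16, made from 15 as in step 11, is trapped with iPrOBpin to give the pinacol boronate F2.
- Suzuki-Miyaura coupling of F1 and F2 (Pd(dppf)Cl2, K3PO4, dioxane/H2O, 80 °C) gives the protected isoflav-3-ene F3.
- Brown asymmetric hydroboration with IpcBH2 made from (-)-α-pinene (antipode chosen by analogy with 1-arylcycloalkenes) adds H to C3 and boron to the less substituted C4 on the same face, giving the organoborane F4.
- NaBO3 oxidation with retention gives the trans-(3R,4S) 4-alcohol F5, which is deprotected under the conditions of step 12 to 19.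

**2. Step 12.**
- What may go wrong: incomplete cleavage of the aryl SEM ether, capture of released formaldehyde by the phenoxides, or base-induced loss of the C4 oxygen through a para-quinone methide at the temperature the SEM group needs.
- The fallback keeps SEM only as a metalation director and swaps it at the robust fragment stage for an all-silyl endgame. It sets out from 15 (through 16) and 5 and comes back at 19.
- Aryllithium 16 is quenched with I2 to give the 6-iodo SEM/TBS ether F6.
- HCl in MeOH (40 °C) removes both SEM and TBS to give (3R)-6-iodo-2,2-dimethylchroman-3,5-diol F7.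
- TBSOTf/2,6-lutidine silylates both hydroxyls to give the bis-TBS iodide F8.
- I/Mg exchange with iPrMgCl·LiCl, kept at or below -20 °C to avoid an O-to-C silyl shift, gives the arylmagnesium chloride F9.
- F9 is coupled with 5 under the cobalt conditions of step 11 to give the all-silyl trans-isoflavan-4-ol F10.
- TBAF in THF at 0 °C to rt then frees 19 without heating and without formaldehyde.

**3. Step 3.**
- What may go wrong: loss of HBr to the chromone followed by over-reduction, or C3 epimerisation too slow for an efficient dynamic resolution.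
- The fallback needs no dynamic resolution and exploits the fact that step 11 erases C3. It sets out from 3 and comes back at 18.
- Corey-Bakshi-Shibata reduction ((R)-Me-CBS cat., BH3·SMe2, THF, -20 °C, base-free) should reduce both enantiomers of 3 from the same carbonyl face. This gives 4 together with its C3 epimer, the (3R,4R)-trans-bromohydrin F11.
- The mixture is silylated as in step 4 to 5 and the trans TBS ether F12, and both converge on 18 in step 11.

Further compounds
F1 | step 11 | 3-bromo-7-(triisopropylsilyloxy)-2H-chromene | BrC1=Cc2ccc(O[Si](C(C)C)(C(C)C)C(C)C)cc2OC1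
F2 | step 11 | 6-(pinacolatoboryl) derivative of 15 | CC1(C)Oc2ccc(B3OC(C)(C)C(C)(C)O3)c(OCOCC[Si](C)(C)C)c2C[C@H]1O[Si](C)(C)C(C)(C)C
F3 | step 11 | protected isoflav-3-ene (7-OTIPS, 2'-OSEM, 3''-OTBS) | CC1(C)Oc2ccc(C3=Cc4ccc(O[Si](C(C)C)(C(C)C)C(C)C)cc4OC3)c(OCOCC[Si](C)(C)C)c2C[C@H]1O[Si](C)(C)C(C)(C)C
F4 | step 11 | (3R,4S)-isoflavan-4-yl(isopinocampheyl)borane | CC1(C)Oc2ccc([C@@H]3COc4cc(O[Si](C(C)C)(C(C)C)C(C)C)ccc4[C@H]3B[C@H]5C[C@H]6C[C@@H]([C@@H]5C)C6(C)C)c(OCOCC[Si](C)(C)C)c2C[C@H]1O[Si](C)(C)C(C)(C)C
F5 | step 11 | (3R,4S)-trans-isoflavan-4-ol with 7-OTIPS, 2'-OSEM, 3''-OTBS | CC1(C)Oc2ccc([C@@H]3COc4cc(O[Si](C(C)C)(C(C)C)C(C)C)ccc4[C@H]3O)c(OCOCC[Si](C)(C)C)c2C[C@H]1O[Si](C)(C)C(C)(C)C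
F6 | step 12 | (3R)-3-(tert-butyldimethylsilyloxy)-6-iodo-2,2-dimethyl-5-{[2-(trimethylsilyl)ethoxy]methoxy}chroman | CC1(C)Oc2ccc(I)c(OCOCC[Si](C)(C)C)c2C[C@H]1O[Si](C)(C)C(C)(C)C
F7 | step 12 | (3R)-6-iodo-2,2-dimethylchroman-3,5-diol | CC1(C)Oc2ccc(I)c(O)c2C[C@H]1O
F8 | step 12 | (3R)-3,5-bis(tert-butyldimethylsilyloxy)-6-iodo-2,2-dimethylchroman | CC1(C)Oc2ccc(I)c(O[Si](C)(C)C(C)(C)C)c2C[C@H]1O[Si](C)(C)C(C)(C)C
F9 | step 12 | 6-(chloromagnesio) derivative of F8 | CC1(C)Oc2ccc([Mg]Cl)c(O[Si](C)(C)C(C)(C)C)c2C[C@H]1O[Si](C)(C)C(C)(C)C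
F10 | step 12 | (3R,4S,3''R) all-silyl trans-isoflavan-4-ol (7-OTIPS, 4-, 2'- and 3''-OTBS) | CC1(C)Oc2ccc([C@@H]3COc4cc(O[Si](C(C)C)(C(C)C)C(C)C)ccc4[C@H]3O[Si](C)(C)C(C)(C)C)c(O[Si](C)(C)C(C)(C)C)c2C[C@H]1O[Si](C)(C)C(C)(C)C
F11 | step 3 | (3R,4R)-3-bromo-7-(triisopropylsilyloxy)chroman-4-ol (trans) | Br[C@@H]1COc2cc(O[Si](C(C)C)(C(C)C)C(C)C)ccc2[C@H]1O
F12 | step 3 | (3R,4R)-3-bromo-4-(tert-butyldimethylsilyloxy)-7-(triisopropylsilyloxy)chroman | Br[C@@H]1COc2cc(O[Si](C(C)C)(C(C)C)C(C)C)ccc2[C@H]1O[Si](C)(C)C(C)(C)C
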